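**Retrosynthetic overview**

- Feature: in lignan numbering the chain C7–C8–C8'–C9' is read as a γ-butyrolactone ring. C7 (the guaiacyl CH2) is the lactone carbonyl and C9' (the acetoxymethyl carbon) is the ring O–CH. The C8 methyl and the C8'–C7' (syringylmethyl) branch sit trans on that ring.
- Key disconnection: C7'–C8' and C8–C9 are made in one flask. The lithiated syringyl dithiane 12 adds 1,4 to (5R)-menthyloxybutenolide 5, and the enolate is methylated with iodomethane 11 to give 14.
- C7–aryl bond: the auxiliary is first exchanged for a plain lactone (17), so that opening cannot release an aldehyde. Guaiacyl-lithium 18 then adds at C7. The C7 oxygen is removed at the end (reduce, acetylate, hydrogenolyse), the C9' oxygen stays as the acetate, and the C7' sulfur is removed with Raney Ni.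
- Rings: the furanone ring comes from furfural (step 1) and is kept through the key step, which closes no ring. The only ring closure is the relactonization in step 7, and that lactone is opened for good in step 8. The target has no ring besides the two arenes.

Key step: step 6

Remark: the target is (8S,8'R), with C9 the methyl and C9' the acetoxymethyl carbon; the C7 carbinol centre made in step 9 is carried as an epimer mixture (compounds 21–23) because step 12 removes it.

**Route**

Step 1
Reactants: 1 furfural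
Product: 3 5-hydroxyfuran-2(5H)-one (racemic), via furfural endoperoxide 2 (not isolated)
Conditions: O2, hν (visible), methylene blue (C16H18ClN3S, cat.), MeOH, 0 °C to rt
Reagents that add atoms: dioxygen O=O
Why: Sensitized singlet-oxygen [4+2] cycloaddition to the furan gives endoperoxide 2, which methanol opens with loss of the formyl carbon as methyl formate (furfural photooxygenation), leaving the hydroxybutenolide.

Step 2
Reactants: 3 5-hydroxyfuran-2(5H)-one; 4 (−)-menthol
Product: 5 (5R)-5-(l-menthyloxy)furan-2(5H)-one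
Conditions: p-TsOH (cat.), toluene, reflux with azeotropic removal of water; crystallization from petroleum ether, mother liquor re-equilibrated with p-TsOH
Reagents that add atoms: none
Why: Acid-catalysed acetalization of the cyclic hemiacylal gives both C5 epimers, which interconvert under the acid, and the (5R)-epimer is expected to crystallize, so the acetal stereocenter is set by crystallization-driven equilibration.

Step 3
Reactants: 6 syringaldehyde
Product: 7 4-(benzyloxy)-3,5-dimethoxybenzaldehyde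
Conditions: BnBr, K2CO3, DMF, 60 °C
Reagents that add atoms: benzyl bromide BrCc1ccccc1
Why: Williamson etherification of the phenoxide masks the acidic phenol before any organolithium chemistry.

Step 4
Reactants: 7 4-(benzyloxy)-3,5-dimethoxybenzaldehyde
Product: 8 2-[4-(benzyloxy)-3,5-dimethoxyphenyl]-1,3-dithiane
Conditions: HS(CH2)3SH, BF3·OEt2 (cat.), CH2Cl2, 0 °C to rt
Reagents that add atoms: propane-1,3-dithiol SCCCS
Why: Lewis-acid-catalysed dithioacetalization of the aryl aldehyde gives the acyl-anion precursor, and the aryl benzyl and methyl ethers tolerate catalytic BF3 at this temperature.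

Step 5
Reactants: 9 4-bromo-2-methoxyphenol
Product: 10 1-(benzyloxy)-4-bromo-2-methoxybenzene
Conditions: BnBr, K2CO3, acetone, reflux
Reagents that add atoms: benzyl bromide BrCc1ccccc1
Why: Williamson etherification protects the guaiacyl phenol so that the bromide can later undergo bromine–lithium exchange.

Step 6
Reactants: 8 2-[4-(benzyloxy)-3,5-dimethoxyphenyl]-1,3-dithiane; 5 (5R)-5-(l-menthyloxy)furan-2(5H)-one; 11 iodomethane
Product: 14 (3R,4R,5R)-4-{2-[4-(benzyloxy)-3,5-dimethoxyphenyl]-1,3-dithian-2-yl}-3-methyl-5-(l-menthyloxy)dihydrofuran-2(3H)-one, via lithiated dithiane 12 (not isolated), via lactone lithium enolate 13 (not isolated)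
Conditions: 8, n-BuLi, THF, −78 to −20 °C; 5, THF, −78 °C; then MeI (11), DMPU, −78 to −20 °C; aq. NH4Cl
Reagents that add atoms: none
Why: n-BuLi removes the C2–H of dithiane 8 to give the aryl-stabilized carbanion 12, which adds as a soft acyl-anion equivalent to C4 of butenolide 5 (Michael-type 1,4-addition), and the resulting lithium lactone enolate 13 is C-methylated at C3 by SN2 attack on iodomethane, so that the C7'–C8' and C8–C9 bonds form in one flask. The closest known reaction type is the tandem conjugate addition–enolate alkylation of lithiated dithioacetals with 5-alkoxybutenolides used for dibenzylbutyrolactone lignans. No ring is closed; the furanone ring of 5 is retained. C4 (the future C8') is set by the (5R)-acetal center, because the carbanion approaches anti to the menthyloxy group, and C3 (the future C8) is set by C4, because iodomethane approaches the enolate anti to the bulky dithianyl substituent, which should give the 3,4-trans-4,5-trans lactone. The step needs 1,4- over 1,2-addition, secured by the delocalized and hindered 2-aryl-dithianyl anion and the activated enoate, and mono-C-methylation, secured by the absence of free base after the addition and by the hindered tertiary α-position of 14.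

Step 7
Reactants: 14 (3R,4R,5R)-4-{2-[4-(benzyloxy)-3,5-dimethoxyphenyl]-1,3-dithian-2-yl}-3-methyl-5-(l-menthyloxy)dihydrofuran-2(3H)-one
Product: 17 (3R,4R)-4-{2-[4-(benzyloxy)-3,5-dimethoxyphenyl]-1,3-dithian-2-yl}-3-methyldihydrofuran-2(3H)-one, via potassium formyl carboxylate 15 (not isolated), via potassium hydroxy carboxylate 16 (not isolated)
Conditions: KOH, NaBH4, EtOH–H2O, 0 °C to rt; then aq. HCl to pH 2, rt
Reagents that add atoms: none
Why: Saponification of the acylal lactone releases menthol and the C9' aldehyde, which borohydride reduces in situ faster than C8' can enolize, and acidification closes the γ-hydroxy acid to the lactone (5-exo-trig lactonization), giving a lactone with C7 still as carbonyl that an aryllithium can open without unmasking an aldehyde.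

Step 8
Reactants: 17 (3R,4R)-4-{2-[4-(benzyloxy)-3,5-dimethoxyphenyl]-1,3-dithian-2-yl}-3-methyldihydrofuran-2(3H)-one; 10 1-(benzyloxy)-4-bromo-2-methoxybenzene
Product: 20 (2R,3R)-1-[4-(benzyloxy)-3-methoxyphenyl]-3-{2-[4-(benzyloxy)-3,5-dimethoxyphenyl]-1,3-dithian-2-yl}-4-hydroxy-2-methylbutan-1-one (in equilibrium with its cyclic hemiketal), via aryllithium 18 (not isolated), via lithium lactolate 19 (not isolated)
Conditions: 10, n-BuLi, THF, −78 °C; added to 17, THF, −78 °C; sat. aq. NH4Cl at −78 °C; used crude without contact with acid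
Reagents that add atoms: none
Why: Bromine–lithium exchange gives the guaiacyl-lithium, whose 1,2-addition to the lactone carbonyl stops at the tetrahedral lithium lactolate 19 at −78 °C, so a single aryl group is delivered to C7 and the neutral quench should leave the C8 center α to the new ketone intact.

Step 9
Reactants: 20 (2R,3R)-1-[4-(benzyloxy)-3-methoxyphenyl]-3-{2-[4-(benzyloxy)-3,5-dimethoxyphenyl]-1,3-dithian-2-yl}-4-hydroxy-2-methylbutan-1-one
Product: 21 (2R,3R)-1-[4-(benzyloxy)-3-methoxyphenyl]-3-{2-[4-(benzyloxy)-3,5-dimethoxyphenyl]-1,3-dithian-2-yl}-2-methylbutane-1,4-diol (both C1 epimers)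
Conditions: NaBH4, MeOH–THF, 0 °C to rt
Reagents that add atoms: none
Why: Borohydride reduction of the aryl ketone (the open form drains the hemiketal) gives the benzylic alcohol, whose configuration is irrelevant because C7 becomes CH2 in step 12.

Step 10
Reactants: 21 (2R,3R)-1-[4-(benzyloxy)-3-methoxyphenyl]-3-{2-[4-(benzyloxy)-3,5-dimethoxyphenyl]-1,3-dithian-2-yl}-2-methylbutane-1,4-diol
Product: 22 (2R,3R)-1-[4-(benzyloxy)-3-methoxyphenyl]-3-{2-[4-(benzyloxy)-3,5-dimethoxyphenyl]-1,3-dithian-2-yl}-2-methylbutane-1,4-diyl diacetate (both C1 epimers)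
Conditions: Ac2O, pyridine, DMAP (cat.), CH2Cl2, 0 °C to rt
Reagents that add atoms: acetic anhydride CC(=O)OC(C)=O
Why: DMAP-catalysed O-acylation esterifies the primary C9' hydroxyl, which is the acetate of the target, and the benzylic C7 hydroxyl, which becomes the leaving group for step 12, while the basic medium avoids ionization at C7.

Step 11
Reactants: 22 (2R,3R)-1-[4-(benzyloxy)-3-methoxyphenyl]-3-{2-[4-(benzyloxy)-3,5-dimethoxyphenyl]-1,3-dithian-2-yl}-2-methylbutane-1,4-diyl diacetate
Product: 23 (2R,3R)-1-[4-(benzyloxy)-3-methoxyphenyl]-3-[4-(benzyloxy)-3,5-dimethoxybenzyl]-2-methylbutane-1,4-diyl diacetate (both C1 epimers)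
Conditions: Raney Ni (W-2, washed neutral), THF–EtOH, rt
Reagents that add atoms: none
Why: Raney Ni hydrogenolysis of the C–S bonds of the benzylic dithioketal (Mozingo-type desulfurization) turns C7' into CH2 without touching C8 or C8', and any benzyl ether or C7 acetate cleaved at this stage converges on 24 in step 12 because no acylation follows.

Step 12
Reactants: 23 (2R,3R)-1-[4-(benzyloxy)-3-methoxyphenyl]-3-[4-(benzyloxy)-3,5-dimethoxybenzyl]-2-methylbutane-1,4-diyl diacetate
Product: 24 (2R,3S)-4-(4-hydroxy-3-methoxyphenyl)-2-(4-hydroxy-3,5-dimethoxybenzyl)-3-methylbutyl acetate (target, CID53359579)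
Conditions: H2 (1–3 atm), 10% Pd/C, EtOAc–EtOH, rt, after chromatographic removal of sulfur residues from 23
Reagents that add atoms: none
Why: Heterogeneous Pd-catalysed hydrogenolysis should cleave the two aryl benzyl ethers and the electron-rich secondary benzylic C7–OAc bond while the primary alkyl acetate at C9' is inert, and under neutral conditions no C7 cation or C7=C8 alkene is formed, so C8 keeps its configuration.

**Compound list**

1 | furfural | O=Cc1ccco1 | starting material
2 | furfural endoperoxide (1-formyl-2,3,7-trioxabicyclo[2.2.1]hept-5-ene) | O=CC12OOC(C=C1)O2 | intermediate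
3 | 5-hydroxyfuran-2(5H)-one (racemic) | O=C1C=CC(O)O1 | intermediate
4 | (−)-menthol, (1R,2S,5R)-2-isopropyl-5-methylcyclohexanol | CC(C)[C@@H]1CC[C@@H](C)C[C@H]1O | starting material
5 | (5R)-5-(l-menthyloxy)furan-2(5H)-one | O=C1C=C[C@H](O[C@@H]2C[C@H](C)CC[C@H]2C(C)C)O1 | intermediate
6 | syringaldehyde | COc1cc(C=O)cc(OC)c1O | starting material
7 | 4-(benzyloxy)-3,5-dimethoxybenzaldehyde | COc1cc(C=O)cc(OC)c1OCc1ccccc1 | intermediate
8 | 2-[4-(benzyloxy)-3,5-dimethoxyphenyl]-1,3-dithiane | COc1cc(C2SCCCS2)cc(OC)c1OCc1ccccc1 | intermediate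
9 | 4-bromo-2-methoxyphenol | COc1cc(Br)ccc1O | starting material
10 | 1-(benzyloxy)-4-bromo-2-methoxybenzene | COc1cc(Br)ccc1OCc1ccccc1 | intermediate
11 | iodomethane | CI | starting material
12 | 2-[4-(benzyloxy)-3,5-dimethoxyphenyl]-2-lithio-1,3-dithiane | [Li]C1(SCCCS1)c1cc(OC)c(OCc2ccccc2)c(OC)c1 | intermediate
13 | lithium enolate of (4R,5R)-4-{2-[4-(benzyloxy)-3,5-dimethoxyphenyl]-1,3-dithian-2-yl}-5-(l-menthyloxy)dihydrofuran-2(3H)-one | [Li]OC1=C[C@H]([C@H](O[C@@H]2C[C@H](C)CC[C@H]2C(C)C)O1)C3(SCCCS3)c4cc(OC)c(OCc5ccccc5)c(OC)c4 | intermediate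
14 | (3R,4R,5R)-4-{2-[4-(benzyloxy)-3,5-dimethoxyphenyl]-1,3-dithian-2-yl}-3-methyl-5-(l-menthyloxy)dihydrofuran-2(3H)-one (3,4-trans, 4,5-trans) | O=C1[C@H](C)[C@H]([C@H](O[C@@H]2C[C@H](C)CC[C@H]2C(C)C)O1)C3(SCCCS3)c4cc(OC)c(OCc5ccccc5)c(OC)c4 | intermediate
15 | potassium (2R,3R)-3-{2-[4-(benzyloxy)-3,5-dimethoxyphenyl]-1,3-dithian-2-yl}-2-methyl-4-oxobutanoate | [K+].[O-]C(=O)[C@H](C)[C@H](C=O)C1(SCCCS1)c1cc(OC)c(OCc2ccccc2)c(OC)c1 | intermediate
16 | potassium (2R,3R)-3-{2-[4-(benzyloxy)-3,5-dimethoxyphenyl]-1,3-dithian-2-yl}-4-hydroxy-2-methylbutanoate | [K+].[O-]C(=O)[C@H](C)[C@H](CO)C1(SCCCS1)c1cc(OC)c(OCc2ccccc2)c(OC)c1 | intermediate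
17 | (3R,4R)-4-{2-[4-(benzyloxy)-3,5-dimethoxyphenyl]-1,3-dithian-2-yl}-3-methyldihydrofuran-2(3H)-one (trans) | O=C1[C@H](C)[C@H](CO1)C3(SCCCS3)c4cc(OC)c(OCc5ccccc5)c(OC)c4 | intermediate
18 | [4-(benzyloxy)-3-methoxyphenyl]lithium | [Li]c1ccc(OCc2ccccc2)c(OC)c1 | intermediate
19 | lithium (3R,4R)-2-[4-(benzyloxy)-3-methoxyphenyl]-4-{2-[4-(benzyloxy)-3,5-dimethoxyphenyl]-1,3-dithian-2-yl}-3-methyltetrahydrofuran-2-olate (C2 unassigned) | [Li]OC1(c2ccc(OCc3ccccc3)c(OC)c2)[C@H](C)[C@H](CO1)C4(SCCCS4)c5cc(OC)c(OCc6ccccc6)c(OC)c5 | intermediate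
20 | (2R,3R)-1-[4-(benzyloxy)-3-methoxyphenyl]-3-{2-[4-(benzyloxy)-3,5-dimethoxyphenyl]-1,3-dithian-2-yl}-4-hydroxy-2-methylbutan-1-one | O=C(c1ccc(OCc2ccccc2)c(OC)c1)[C@H](C)[C@H](CO)C3(SCCCS3)c4cc(OC)c(OCc5ccccc5)c(OC)c4 | intermediate
21 | (2R,3R)-1-[4-(benzyloxy)-3-methoxyphenyl]-3-{2-[4-(benzyloxy)-3,5-dimethoxyphenyl]-1,3-dithian-2-yl}-2-methylbutane-1,4-diol (C1 epimers) | OC(c1ccc(OCc2ccccc2)c(OC)c1)[C@H](C)[C@H](CO)C3(SCCCS3)c4cc(OC)c(OCc5ccccc5)c(OC)c4 | intermediate
22 | (2R,3R)-1-[4-(benzyloxy)-3-methoxyphenyl]-3-{2-[4-(benzyloxy)-3,5-dimethoxyphenyl]-1,3-dithian-2-yl}-2-methylbutane-1,4-diyl diacetate (C1 epimers) | CC(=O)OC(c1ccc(OCc2ccccc2)c(OC)c1)[C@H](C)[C@H](COC(C)=O)C3(SCCCS3)c4cc(OC)c(OCc5ccccc5)c(OC)c4 | intermediate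
23 | (2R,3R)-1-[4-(benzyloxy)-3-methoxyphenyl]-3-[4-(benzyloxy)-3,5-dimethoxybenzyl]-2-methylbutane-1,4-diyl diacetate (C1 epimers) | CC(=O)OC(c1ccc(OCc2ccccc2)c(OC)c1)[C@H](C)[C@H](COC(C)=O)Cc3cc(OC)c(OCc4ccccc4)c(OC)c3 | intermediate
24 | (2R,3S)-4-(4-hydroxy-3-methoxyphenyl)-2-(4-hydroxy-3,5-dimethoxybenzyl)-3-methylbutyl acetate | COc1cc(C[C@H](C)[C@H](COC(C)=O)Cc2cc(OC)c(O)c(OC)c2)ccc1O | target

**Step count**

Total: 12 steps. Longest linear sequence: 9 steps (1, 2, 6, 7, 8, 9, 10, 11, 12; the branch 3, 4, 6–12 is equally long).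

**Steps most likely to fail, with fallbacks**

Step 6. The hindered lactone enolate may be methylated incompletely or without facial control (proton transfer, cis/trans mixtures), or part of the carbanion may add to the carbonyl. The fallback sets out from 5 and 8 and separates the two bond formations. The conjugate addition is run alone (n-BuLi, THF, −78 °C, then NH4Cl) to give the unmethylated adduct (4R,5R)-4-{2-[4-(benzyloxy)-3,5-dimethoxyphenyl]-1,3-dithian-2-yl}-5-(l-menthyloxy)dihydrofuran-2(3H)-one F1, which can be purified. Its enolate (again 13) is then generated with LiN(i-Pr)2 in THF at −78 °C and methylated with 11. Any cis component is equilibrated to the trans isomer with catalytic DBU, since C3 is the only base-epimerizable center. The sequence returns to the route at 14.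

Step 8. The basic aryllithium may enolize the α-branched lactone instead of adding, a second equivalent may add if the lactolate collapses early, or the hemiketal form of 20 may dehydrate toward a dihydrofuran with loss of C8. The fallback sets out from 17 and moves the aryl addition to the aldehyde oxidation level. i-Bu2AlH (CH2Cl2, −78 °C) gives the lactol (3R,4R)-4-{2-[4-(benzyloxy)-3,5-dimethoxyphenyl]-1,3-dithian-2-yl}-3-methyltetrahydrofuran-2-ol F2. The Grignard reagent [4-(benzyloxy)-3-methoxyphenyl]magnesium bromide F3, made from 10 and Mg in THF, is added in excess at 0 °C. It attacks the open hydroxy-aldehyde form of F2, which is a better electrophile than the lactone and cannot be attacked twice. This gives the diol directly, and the sequence returns to the route at 21 without passing through 20.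

Step 12. Hydrogenolysis of the secondary benzylic C7–O bond may stall after debenzylation, or C7 may ionize, with elimination toward C8 or Friedel–Crafts closure onto the electron-rich syringyl ring. The fallback sets out from 20 and removes the C7 oxygen by a radical path (Barton–McCombie deoxygenation) that involves neither a cation nor an alkene.
- Ac2O and pyridine give the keto acetate (2R,3R)-4-[4-(benzyloxy)-3-methoxyphenyl]-2-{2-[4-(benzyloxy)-3,5-dimethoxyphenyl]-1,3-dithian-2-yl}-3-methyl-4-oxobutyl acetate F4.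
- NaBH4 in MeOH–THF at −20 °C gives the hydroxy acetate (2R,3R)-4-[4-(benzyloxy)-3-methoxyphenyl]-2-{2-[4-(benzyloxy)-3,5-dimethoxyphenyl]-1,3-dithian-2-yl}-4-hydroxy-3-methylbutyl acetate F5.
- Raney Ni in THF–EtOH gives (2R,3R)-4-[4-(benzyloxy)-3-methoxyphenyl]-2-[4-(benzyloxy)-3,5-dimethoxybenzyl]-4-hydroxy-3-methylbutyl acetate F6.
- O-Phenyl chlorothionoformate with pyridine and DMAP gives the thionocarbonate O-{(2R,3R)-4-acetoxy-1-[4-(benzyloxy)-3-methoxyphenyl]-3-[4-(benzyloxy)-3,5-dimethoxybenzyl]-2-methylbutyl} O-phenyl carbonothioate F7.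
- Bu3SnH and AIBN in toluene at 80 °C give (2R,3S)-4-[4-(benzyloxy)-3-methoxyphenyl]-2-[4-(benzyloxy)-3,5-dimethoxybenzyl]-3-methylbutyl acetate F8.
- H2 over Pd/C then has only the two benzyl ethers to cleave, and the sequence returns to the route at 24.

**Further compounds**

F1 | step 6 | (4R,5R)-4-{2-[4-(benzyloxy)-3,5-dimethoxyphenyl]-1,3-dithian-2-yl}-5-(l-menthyloxy)dihydrofuran-2(3H)-one | O=C1C[C@H]([C@H](O[C@@H]2C[C@H](C)CC[C@H]2C(C)C)O1)C3(SCCCS3)c4cc(OC)c(OCc5ccccc5)c(OC)c4
F2 | step 8 | (3R,4R)-4-{2-[4-(benzyloxy)-3,5-dimethoxyphenyl]-1,3-dithian-2-yl}-3-methyltetrahydrofuran-2-ol (both anomers) | OC1[C@H](C)[C@H](CO1)C3(SCCCS3)c4cc(OC)c(OCc5ccccc5)c(OC)c4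
F3 | step 8 | [4-(benzyloxy)-3-methoxyphenyl]magnesium bromide | Br[Mg]c1ccc(OCc2ccccc2)c(OC)c1
F4 | step 12 | (2R,3R)-4-[4-(benzyloxy)-3-methoxyphenyl]-2-{2-[4-(benzyloxy)-3,5-dimethoxyphenyl]-1,3-dithian-2-yl}-3-methyl-4-oxobutyl acetate | O=C(c1ccc(OCc2ccccc2)c(OC)c1)[C@H](C)[C@H](COC(C)=O)C3(SCCCS3)c4cc(OC)c(OCc5ccccc5)c(OC)c4
F5 | step 12 | (2R,3R)-4-[4-(benzyloxy)-3-methoxyphenyl]-2-{2-[4-(benzyloxy)-3,5-dimethoxyphenyl]-1,3-dithian-2-yl}-4-hydroxy-3-methylbutyl acetate (C4 epimers) | OC(c1ccc(OCc2ccccc2)c(OC)c1)[C@H](C)[C@H](COC(C)=O)C3(SCCCS3)c4cc(OC)c(OCc5ccccc5)c(OC)c4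
F6 | step 12 | (2R,3R)-4-[4-(benzyloxy)-3-methoxyphenyl]-2-[4-(benzyloxy)-3,5-dimethoxybenzyl]-4-hydroxy-3-methylbutyl acetate (C4 epimers) | OC(c1ccc(OCc2ccccc2)c(OC)c1)[C@H](C)[C@H](COC(C)=O)Cc3cc(OC)c(OCc4ccccc4)c(OC)c3
F7 | step 12 | O-{(2R,3R)-4-acetoxy-1-[4-(benzyloxy)-3-methoxyphenyl]-3-[4-(benzyloxy)-3,5-dimethoxybenzyl]-2-methylbutyl} O-phenyl carbonothioate (C1 epimers) | S=C(Oc1ccccc1)OC(c2ccc(OCc3ccccc3)c(OC)c2)[C@H](C)[C@H](COC(C)=O)Cc4cc(OC)c(OCc5ccccc5)c(OC)c4
F8 | step 12 | (2R,3S)-4-[4-(benzyloxy)-3-methoxyphenyl]-2-[4-(benzyloxy)-3,5-dimethoxybenzyl]-3-methylbutyl acetate | C(c1ccc(OCc2ccccc2)c(OC)c1)[C@H](C)[C@H](COC(C)=O)Cc3cc(OC)c(OCc4ccccc4)c(OC)c3
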